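Rings B and C are cut together at C4–C5 and C1–C10. The feature exploited is that carbinol C10, common to cyclohexane ring A, cyclohexene ring B and the furan-fused cycloheptanone ring C, is a latent enol carbon enolisable only towards C5, while ring B carries the C18 carboxyl on C4 and the furan on C1: exactly what remains when a 2-pyrone has added to an enol ether and expelled CO2. The precursor is a ring A C5=C10 triethylsilyl enol ether whose C9 side chain ends in a 3-furyl ketone bearing a 6-methoxycarbonyl-2-pyrone on furan C2. One thermal operation forms both bonds, both rings and the C5/C10 stereocentres.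

Key step: step 17

Remark: clerodane-type locants are used from ring A onwards (C1 furan-bearing CH, C4 lactone α-carbon, C5 quaternary carbon bearing C19H2O, C7 oxygenated CH, C8 and C9 methyl-bearing carbons, C10 carbinol, C11 CH2, C12 ketone, C18 carboxyl); TBS = tert-butyldimethylsilyl, TES = triethylsilyl; 2-oxo-2H-pyran-6-carboxylic acid is assumed to be purchasable.

Step 1
Reactants: 1 2,3-dimethylphenol
Product: 3 4,4-dimethoxy-2,3-dimethylcyclohexa-2,5-dien-1-one, via 4-methoxy-2,3-dimethylphenol 2 (not isolated)
Conditions: PhI(OAc)2 (2.2 equiv), MeOH, 0 °C → rt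
Reagents that add atoms: methanol (CO)
Why: Hypervalent-iodine oxidative dearomatisation: the phenol is oxidised twice at its free para position with capture of methanol each time (through 2), and the resulting ketal carbon (future C10) cannot rearomatise.

Step 2
Reactants: 3 4,4-dimethoxy-2,3-dimethylcyclohexa-2,5-dien-1-one
Product: 4 4,4-dimethoxy-2,3-dimethylcyclohex-2-en-1-one
Conditions: H2 (1 atm), RhCl(PPh3)3 (5 mol%), PhMe, rt
Reagents that add atoms: none
Why: Homogeneous hydrogenation with RhCl(PPh3)3 should saturate the unhindered disubstituted alkene and leave the tetrasubstituted enone alkene and the acid-sensitive ketal intact, avoiding the rearomatisation that acidic or heterogeneous catalysts can cause.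

Step 3
Reactants: 4 4,4-dimethoxy-2,3-dimethylcyclohex-2-en-1-one
Product: 5 (R)-4,4-dimethoxy-2,3-dimethylcyclohex-2-en-1-ol
Conditions: (S)-2-methyl-CBS-oxazaborolidine (20 mol%), BH3·SMe2, THF, −20 °C; MeOH, then aq. NH4Cl
Reagents that add atoms: none
Why: Corey–Bakshi–Shibata reduction: the ketone binds the oxazaborolidine boron with its larger α-methylalkenyl arm turned away so that coordinated borane delivers hydride to one carbonyl face, which by the standard model gives the (R)-carbinol (future C7) with the (S)-catalyst.

Step 4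
Reactants: 5 (R)-4,4-dimethoxy-2,3-dimethylcyclohex-2-en-1-ol
Product: 7 (R)-4-(tert-butyldimethylsilyloxy)-2,3-dimethylcyclohex-2-en-1-one, via silyl ether ketal 6 (not isolated)
Conditions: TBSCl, imidazole, CH2Cl2, rt; then 5% aq. oxalic acid, THF, rt
Reagents that add atoms: tert-butyldimethylsilyl chloride (CC(C)(C)[Si](C)(C)Cl); water (O)
Why: Imidazole-promoted silylation is followed in the same flask by mild acid hydrolysis of the allylic dimethyl ketal (far more labile than a secondary TBS ether), which unveils the transposed enone carbonyl (future C10) without touching C7.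

Step 5
Reactants: 7 (R)-4-(tert-butyldimethylsilyloxy)-2,3-dimethylcyclohex-2-en-1-one
Product: 8 (3S,4R)-4-(tert-butyldimethylsilyloxy)-2,3-dimethyl-1-(triethylsilyloxy)cyclohex-1-ene
Conditions: Et3SiH (1.5 equiv), RhCl(PPh3)3 (2 mol%), PhMe, 60 °C
Reagents that add atoms: triethylsilane (CC[SiH](CC)CC)
Why: Rhodium-catalysed 1,4-hydrosilylation of the enone puts silicon on oxygen and hydride on the β-carbon C8 from the face opposite the adjacent C7 siloxy group, so the C8 methyl ends cis to the C7 oxygen while the enolate is stored regiospecifically as the C9=C10 silyl enol ether.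

Step 6
Reactants: 8 (3S,4R)-4-(tert-butyldimethylsilyloxy)-2,3-dimethyl-1-(triethylsilyloxy)cyclohex-1-ene; 9 allyl bromide
Product: 11 (2S,3S,4R)-2-allyl-4-(tert-butyldimethylsilyloxy)-2,3-dimethylcyclohexan-1-one, via lithium enolate 10 (not isolated)
Conditions: MeLi, THF, 0 °C → rt; then DMPU, allyl bromide, −78 → 0 °C
Reagents that add atoms: none
Why: MeLi cleaves the Si–O bond to give the regiodefined lithium enolate 10 without equilibration towards C5, and C-allylation (enolate alkylation) occurs by axial attack on the face opposite the adjacent C8 methyl, creating quaternary C9 with the allyl group (C11) trans to that methyl.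

Step 7
Reactants: 11 (2S,3S,4R)-2-allyl-4-(tert-butyldimethylsilyloxy)-2,3-dimethylcyclohexan-1-one
Product: 13 2-[(1S,2S,3R)-3-(tert-butyldimethylsilyloxy)-1,2-dimethyl-6-oxocyclohexyl]acetaldehyde, via ozonide 12 (not isolated)
Conditions: O3, CH2Cl2, −78 °C; then PPh3, −78 °C → rt
Reagents that add atoms: ozone ([O-][O+]=O)
Why: Ozonolysis with reductive work-up cleaves the only C=C bond to the C12 aldehyde through ozonide 12, leaving the ketone, the silyl ether and the three stereocentres untouched.

Step 8
Reactants: 13 2-[(1S,2S,3R)-3-(tert-butyldimethylsilyloxy)-1,2-dimethyl-6-oxocyclohexyl]acetaldehyde; 14 3-bromofuran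
Product: 17 (2S,3S,4R)-4-(tert-butyldimethylsilyloxy)-2-[2-(furan-3-yl)-2-hydroxyethyl]-2,3-dimethylcyclohexan-1-one (both carbinol epimers), via 3-furyllithium 15 (not isolated), via 3-furyltitanium triisopropoxide 16 (not isolated)
Conditions: 14, n-BuLi, THF, −78 °C; ClTi(OiPr)3, −78 °C; then 13, −78 → 0 °C; H2O
Reagents that add atoms: none
Why: Bromine–lithium exchange at −78 °C gives 3-furyllithium without isomerisation, and transmetalation to the aryltitanium triisopropoxide makes the 1,2-addition selective for the aldehyde over the hindered C10 ketone and suppresses enolisation; the new carbinol centre is an inconsequential mixture because it is oxidised in step 9.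

Step 9
Reactants: 17 (2S,3S,4R)-4-(tert-butyldimethylsilyloxy)-2-[2-(furan-3-yl)-2-hydroxyethyl]-2,3-dimethylcyclohexan-1-one
Product: 18 (2S,3S,4R)-4-(tert-butyldimethylsilyloxy)-2-[2-(furan-3-yl)-2-oxoethyl]-2,3-dimethylcyclohexan-1-one
Conditions: DMP, CH2Cl2, rt
Reagents that add atoms: none
Why: Dess–Martin oxidation converts the secondary carbinol, which is in equilibrium with its five-membered lactol onto C10, into the aryl ketone under mild conditions that epimerise nothing.

Step 10
Reactants: 18 (2S,3S,4R)-4-(tert-butyldimethylsilyloxy)-2-[2-(furan-3-yl)-2-oxoethyl]-2,3-dimethylcyclohexan-1-one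
Product: 19 (4R,5S,6S)-4-(tert-butyldimethylsilyloxy)-6-[2-(furan-3-yl)-2-oxoethyl]-5,6-dimethylcyclohex-2-en-1-one
Conditions: IBX (2 equiv), DMSO–PhF, 70 °C
Reagents that add atoms: none
Why: IBX dehydrogenation of a ketone through its enol: the C10 ketone has β-hydrogens only at C6 (C9 is quaternary) and the C12 ketone has none, so the C5=C6 enone is the only dehydrogenation product possible.

Step 11
Reactants: 19 (4R,5S,6S)-4-(tert-butyldimethylsilyloxy)-6-[2-(furan-3-yl)-2-oxoethyl]-5,6-dimethylcyclohex-2-en-1-one; 20 formaldehyde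
Product: 21 (4R,5S,6S)-4-(tert-butyldimethylsilyloxy)-6-[2-(furan-3-yl)-2-oxoethyl]-2-(hydroxymethyl)-5,6-dimethylcyclohex-2-en-1-one
Conditions: 37% aq. HCHO, DMAP (30 mol%), THF–H2O, rt
Reagents that add atoms: none
Why: Morita–Baylis–Hillman reaction: DMAP adds reversibly to the unsubstituted β-carbon C6, the enolate is hydroxymethylated at C5 by formaldehyde and loss of DMAP restores the enone, no stereocentre being created or disturbed.

Step 12
Reactants: 21 (4R,5S,6S)-4-(tert-butyldimethylsilyloxy)-6-[2-(furan-3-yl)-2-oxoethyl]-2-(hydroxymethyl)-5,6-dimethylcyclohex-2-en-1-one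
Product: 22 (4R,5S,6S)-4-(tert-butyldimethylsilyloxy)-2-[(tert-butyldimethylsilyloxy)methyl]-6-[2-(furan-3-yl)-2-oxoethyl]-5,6-dimethylcyclohex-2-en-1-one
Conditions: TBSCl, imidazole, DMF, rt
Reagents that add atoms: tert-butyldimethylsilyl chloride (CC(C)(C)[Si](C)(C)Cl)
Why: Standard imidazole-promoted silylation of the primary allylic alcohol protects C19 for the palladium and rhodium steps.

Step 13
Reactants: 23 2-oxo-2H-pyran-6-carboxylic acid
Product: 24 methyl 2-oxo-2H-pyran-6-carboxylate
Conditions: MeOH, H2SO4 (cat.), reflux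
Reagents that add atoms: methanol (CO)
Why: Acid-catalysed Fischer esterification in methanol, conditions under which the 2-pyrone ring is stable.

Step 14
Reactants: 24 methyl 2-oxo-2H-pyran-6-carboxylate
Product: 26 methyl 3-bromo-2-oxo-2H-pyran-6-carboxylate, via dibromide 25 (not isolated)
Conditions: Br2, CH2Cl2, 0 °C → rt; then Et3N, 0 °C
Reagents that add atoms: bromine (BrBr)
Why: Bromination–dehydrobromination, the standard entry to 3-bromo-2-pyrones: electrophilic bromine attacks C3 (the α-carbon at the end of the ring-oxygen-conjugated diene) to give dibromide 25, from which triethylamine removes the acidic C3 hydrogen with loss of the C4 bromide.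

Step 15
Reactants: 22 (4R,5S,6S)-4-(tert-butyldimethylsilyloxy)-2-[(tert-butyldimethylsilyloxy)methyl]-6-[2-(furan-3-yl)-2-oxoethyl]-5,6-dimethylcyclohex-2-en-1-one; 26 methyl 3-bromo-2-oxo-2H-pyran-6-carboxylate
Product: 27 pyronyl enone (22 carrying the 6-methoxycarbonyl-2-oxo-2H-pyran-3-yl group on furan C2)
Conditions: Pd(PPh3)4 (10 mol%), KOAc, PhMe, 110 °C
Reagents that add atoms: none
Why: Palladium-catalysed direct C–H arylation by concerted metalation–deprotonation: with a zerovalent palladium phosphine catalyst and acetate in toluene, furans carrying a 3-carbonyl group are arylated at C2 (between the ring oxygen and the acyl group), and the C–Br bond of the 3-bromo-2-pyrone undergoes oxidative addition easily.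

Step 16
Reactants: 27 pyronyl enone
Product: 28 C5=C10 triethylsilyl enol ether of 27 (C6 now CH2; C7-OTBS and C19-OTBS retained)
Conditions: Et3SiH (1.5 equiv), RhCl(PPh3)3 (3 mol%), PhMe, 40 °C
Reagents that add atoms: triethylsilane (CC[SiH](CC)CC)
Why: Rhodium-catalysed 1,4-hydrosilylation is characteristic of conjugated enones and is expected to leave the hindered aryl ketone, the ester and the pseudo-aromatic pyrone alone; hydride goes to C6 and silicon to oxygen, so the tetrasubstituted C5=C10 enol ether forms regiospecifically and no stereocentre is created.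

Step 17
Reactants: 28 C5=C10 triethylsilyl enol ether
Product: 30 tricyclic dienoate (rings A, B and C; methyl C18 ester on C4; C1=C2 and C3=C4 diene; C10-OTES; C7-OTBS; C19-OTBS), via bridged lactone 29 (not isolated)
Conditions: PhMe (0.01 M, degassed), BHT (cat.), sealed tube, 130 °C
Reagents that add atoms: none
Why: Thermal inverse-electron-demand Diels–Alder reaction in which the electron-rich C5=C10 silyl enol ether adds across C3 and C6 of the pyrone, whose LUMO is lowered by the 6-ester and the 3-acylfuryl group, to give bridged lactone 29, which expels CO2 by retro-[4+2] at the same temperature; because C5 and C10 are fully substituted the diene cannot aromatise and 30 should persist. The closest known reaction type is the cycloaddition of electron-poor 2-pyrones with enol ethers and ketene acetals followed by CO2 extrusion, tethered cases included. Ring B closes as the six-membered cycloaddition ring itself (bonds C5–C4 and C10–C1), and ring C closes as the seven-membered ring of a fused-mode intramolecular cycloaddition, the five-atom tether (C9, C11, C12 and two furan carbons) joining dienophile carbon C10 to diene terminus pyrone C3 and being preorganised by its three sp2 atoms and the gem-disubstituted C9. C5 and C10 are created together under control of the C9 stereocentre: the tether can bring the pyrone only to the ring A face that carries C11, and suprafacial addition then places the new C5–C4 and C10–C1 bonds cis to each other and to C11 (rings A/B and A/C cis-fused). Regiochemistry is imposed by the tether, the endo/exo question disappears with CO2 and quaternary C9 allows only one enol ether, so diastereofacial selectivity is the sole requirement and the C9 anchor secures it.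

Step 18
Reactants: 30 tricyclic dienoate
Product: 32 1,2-dehydro lactone diol (18,19-lactone closed; free C7 and C10 hydroxyls; C1=C2 and C3=C4 diene), via triol ester 31 (not isolated)
Conditions: 48% aq. HF, MeCN, 0 °C → rt
Reagents that add atoms: none
Why: HF cleaves the primary and secondary TBS ethers and the tertiary TES ether (Si–F bond formation), and the liberated C19 alcohol then closes the five-membered lactone onto the adjacent C18 methyl ester under the same acidic conditions (transesterification), the stereocentres being untouched.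

Step 19
Reactants: 32 1,2-dehydro lactone diol
Product: 33 7-deacetyl target (C1–C2 saturated; H-1 cis to the C10 hydroxyl)
Conditions: H2 (1 atm), [Ir(cod)(PCy3)(py)]PF6 (10 mol%), CH2Cl2, rt
Reagents that add atoms: none
Why: Hydroxyl-directed homogeneous hydrogenation: the cationic iridium catalyst binds the allylic tertiary C10 hydroxyl and delivers H2 to C1=C2 from that face, which is also the open face of the cis-fused rings A and B, so H-1 ends cis to the hydroxyl, while the electron-poor C3=C4 lactone alkene and the furan are expected to react more slowly.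

Step 20
Reactants: 33 7-deacetyl target
Product: 34 target CNP0329797.1
Conditions: Ac2O, pyridine, DMAP (cat.), CH2Cl2, 0 °C → rt
Reagents that add atoms: acetic anhydride (CC(=O)OC(C)=O)
Why: Nucleophile-catalysed acetylation discriminates sterically, the secondary C7 alcohol reacting while the tertiary C10 alcohol flanked by two quaternary carbons does not, and the near-neutral conditions avoid a retro-aldol opening of the C10–C1 bond.

Compound list
1 | 2,3-dimethylphenol | Cc1cccc(O)c1C | starting material
2 | 4-methoxy-2,3-dimethylphenol | COc1ccc(O)c(C)c1C | intermediate (not isolated)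
3 | 4,4-dimethoxy-2,3-dimethylcyclohexa-2,5-dien-1-one | COC1(OC)C=CC(=O)C(C)=C1C | intermediate
4 | 4,4-dimethoxy-2,3-dimethylcyclohex-2-en-1-one | COC1(OC)CCC(=O)C(C)=C1C | intermediate
5 | (R)-4,4-dimethoxy-2,3-dimethylcyclohex-2-en-1-ol | O[C@@H]1CCC(OC)(OC)C(C)=C1C | intermediate
6 | TBS ether of 5 (silyl ether ketal) | CC(C)(C)[Si](C)(C)O[C@@H]1CCC(OC)(OC)C(C)=C1C | intermediate (not isolated)
7 | (R)-4-(tert-butyldimethylsilyloxy)-2,3-dimethylcyclohex-2-en-1-one | CC(C)(C)[Si](C)(C)O[C@@H]1CCC(=O)C(C)=C1C | intermediate
8 | (3S,4R)-4-(tert-butyldimethylsilyloxy)-2,3-dimethyl-1-(triethylsilyloxy)cyclohex-1-ene | CC(C)(C)[Si](C)(C)O[C@@H]1CCC(O[Si](CC)(CC)CC)=C(C)[C@@H]1C | intermediate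
9 | allyl bromide | C=CCBr | starting material
10 | lithium enolate of 8 (C9=C10) | CC(C)(C)[Si](C)(C)O[C@@H]1CCC(O[Li])=C(C)[C@@H]1C | intermediate (not isolated)
11 | (2S,3S,4R)-2-allyl-4-(tert-butyldimethylsilyloxy)-2,3-dimethylcyclohexan-1-one | CC(C)(C)[Si](C)(C)O[C@@H]1CCC(=O)[C@@](C)(CC=C)[C@@H]1C | intermediate
12 | ozonide (1,2,4-trioxolane) of 11, ozonide carbon unassigned | CC(C)(C)[Si](C)(C)O[C@@H]1CCC(=O)[C@@](C)(CC2OCOO2)[C@@H]1C | intermediate (not isolated)
13 | 2-[(1S,2S,3R)-3-(tert-butyldimethylsilyloxy)-1,2-dimethyl-6-oxocyclohexyl]acetaldehyde | CC(C)(C)[Si](C)(C)O[C@@H]1CCC(=O)[C@@](C)(CC=O)[C@@H]1C | intermediate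
14 | 3-bromofuran | Brc1ccoc1 | starting material
15 | 3-furyllithium | [Li]c1ccoc1 | intermediate (not isolated)
16 | 3-furyltitanium triisopropoxide | CC(C)O[Ti](OC(C)C)(OC(C)C)c1ccoc1 | intermediate (not isolated)
17 | (2S,3S,4R)-4-(tert-butyldimethylsilyloxy)-2-[2-(furan-3-yl)-2-hydroxyethyl]-2,3-dimethylcyclohexan-1-one, carbinol epimers | CC(C)(C)[Si](C)(C)O[C@@H]1CCC(=O)[C@@](C)(CC(O)c2ccoc2)[C@@H]1C | intermediate
18 | (2S,3S,4R)-4-(tert-butyldimethylsilyloxy)-2-[2-(furan-3-yl)-2-oxoethyl]-2,3-dimethylcyclohexan-1-one | CC(C)(C)[Si](C)(C)O[C@@H]1CCC(=O)[C@@](C)(CC(=O)c2ccoc2)[C@@H]1C | intermediate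
19 | (4R,5S,6S)-4-(tert-butyldimethylsilyloxy)-6-[2-(furan-3-yl)-2-oxoethyl]-5,6-dimethylcyclohex-2-en-1-one | CC(C)(C)[Si](C)(C)O[C@@H]1C=CC(=O)[C@@](C)(CC(=O)c2ccoc2)[C@@H]1C | intermediate
20 | formaldehyde | C=O | starting material
21 | (4R,5S,6S)-4-(tert-butyldimethylsilyloxy)-6-[2-(furan-3-yl)-2-oxoethyl]-2-(hydroxymethyl)-5,6-dimethylcyclohex-2-en-1-one | CC(C)(C)[Si](C)(C)O[C@@H]1C=C(CO)C(=O)[C@@](C)(CC(=O)c2ccoc2)[C@@H]1C | intermediate
22 | (4R,5S,6S)-4-(tert-butyldimethylsilyloxy)-2-[(tert-butyldimethylsilyloxy)methyl]-6-[2-(furan-3-yl)-2-oxoethyl]-5,6-dimethylcyclohex-2-en-1-one | CC(C)(C)[Si](C)(C)O[C@@H]1C=C(CO[Si](C)(C)C(C)(C)C)C(=O)[C@@](C)(CC(=O)c2ccoc2)[C@@H]1C | intermediate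
23 | 2-oxo-2H-pyran-6-carboxylic acid | OC(=O)C1=CC=CC(=O)O1 | starting material
24 | methyl 2-oxo-2H-pyran-6-carboxylate | COC(=O)C1=CC=CC(=O)O1 | intermediate
25 | methyl 3,4-dibromo-2-oxo-3,4-dihydro-2H-pyran-6-carboxylate (racemic; both centres lost in the elimination) | COC(=O)C1=CC(Br)C(Br)C(=O)O1 | intermediate (not isolated)
26 | methyl 3-bromo-2-oxo-2H-pyran-6-carboxylate | COC(=O)C1=CC=C(Br)C(=O)O1 | intermediate
27 | pyronyl enone: 22 with the 6-methoxycarbonyl-2-oxo-2H-pyran-3-yl group on furan C2 | CC(C)(C)[Si](C)(C)O[C@@H]1C=C(CO[Si](C)(C)C(C)(C)C)C(=O)[C@@](C)(CC(=O)c2ccoc2C2=CC=C(C(=O)OC)OC2=O)[C@@H]1C | intermediate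
28 | C5=C10 triethylsilyl enol ether of 27 (key precursor) | CC(C)(C)[Si](C)(C)O[C@@H]1CC(CO[Si](C)(C)C(C)(C)C)=C(O[Si](CC)(CC)CC)[C@@](C)(CC(=O)c2ccoc2C2=CC=C(C(=O)OC)OC2=O)[C@@H]1C | intermediate
29 | bridged bicyclic lactone cycloadduct (C5–pyrone C6 and C10–pyrone C3 bonds on the C11 face; the two bridgeheads may be endo or exo and are left open) | CC(C)(C)[Si](C)(C)O[C@@H]1C[C@@]2(CO[Si](C)(C)C(C)(C)C)C3(C(=O)OC)C=CC4(C(=O)O3)c3occc3C(=O)C[C@@](C)([C@@H]1C)[C@@]24O[Si](CC)(CC)CC | intermediate (not isolated)
30 | tricyclic dienoate: C18 methyl ester on C4, C1=C2/C3=C4 diene, C10-OTES, C7-OTBS, C19-OTBS; C4 and C1 cis to C11 | CC(C)(C)[Si](C)(C)O[C@@H]1C[C@@]3(CO[Si](C)(C)C(C)(C)C)C(C(=O)OC)=CC=C2c4occc4C(=O)C[C@@](C)([C@@H]1C)[C@]23O[Si](CC)(CC)CC | intermediate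
31 | triol ester: fully desilylated 30 | O[C@@H]1C[C@@]3(CO)C(C(=O)OC)=CC=C2c4occc4C(=O)C[C@@](C)([C@@H]1C)[C@]23O | intermediate (not isolated)
32 | 1,2-dehydro lactone diol | O[C@@H]1C[C@@]23COC(=O)C2=CC=C2c4occc4C(=O)C[C@@](C)([C@@H]1C)[C@]23O | intermediate
33 | 7-deacetyl target (H-1 cis to the C10 hydroxyl) | O[C@@H]1C[C@@]23COC(=O)C2=CC[C@H]2c4occc4C(=O)C[C@@](C)([C@@H]1C)[C@]23O | intermediate
34 | CNP0329797.1 (on ring A the C7 acetoxy, the C8 and C9 methyls, the C10 hydroxyl and C19 share one face; C11, C1 and C4 lie on the other) | CC(=O)O[C@@H]1C[C@@]23COC(=O)C2=CC[C@H]2c4occc4C(=O)C[C@@](C)([C@@H]1C)[C@]23O | target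

Total step count: 20. Longest linear sequence: 18 steps (steps 1–12 and 15–20, from 2,3-dimethylphenol); the bromopyrone branch takes 2 steps (13–14).

Steps most likely to fail

Step 17. The cycloaddition may be too slow for steric reasons, since a tetrasubstituted enol ether must bond to two substituted pyrone termini and create two adjacent quaternary centres. Protodesilylation or thermal decomposition of the enol ether could then win. The fallback gives up the pericyclic mode for a stepwise anionic annulation. Setting out from 28, anhydrous fluoride (tetrabutylammonium difluorotriphenylsilicate, THF, −78 → 25 °C) would free the C5/C10 enolate, a far stronger nucleophile than the silyl enol ether. C5 should then add to the electrophilic pyrone C6 (Michael addition), and the resulting pyranone enolate should close through pyrone C3 onto the regenerated C10 ketone (aldol) to give the bridged hydroxy lactone F1. Warming (PhMe, 80 °C) should expel CO2 to leave the C10 carbinol dienoate F2. Treating F2 under the conditions of step 18 removes the two remaining silyl groups and lactonises (through 31), coming back to the route at 32.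

Step 15. Regiocontrol may be lost (arylation at furan C5 instead of C2), or the bromopyrone may be consumed by reductive debromination or homocoupling before C–H cleavage occurs. The fallback separates C–H functionalisation from C–C coupling. Setting out from 22, ketone-directed iridium-catalysed ortho C–H borylation ([Ir(OMe)(cod)]2, AsPh3, B2pin2, octane, 100 °C) should give the furan-2-boronate F3. Suzuki–Miyaura coupling of F3 with 26 (Pd(dppf)Cl2, K3PO4, dioxane–H2O, 60 °C) comes back to the route at 27.

Step 19. Chemoselectivity within the conjugated dienyl lactone may be lost, through over-reduction of C3=C4 or of the furan, or the catalyst may be inhibited by diene chelation. The fallback replaces 1,2-hydrogenation by 1,4-hydrogenation plus conjugative isomerisation. Setting out from 32, (η6-C10H8)Cr(CO)3 (cat.), H2 (20 atm), THF, 45 °C should add hydrogen to C1 and C4 of the s-cis-locked diene from the open, hydroxyl-bearing face, giving the β,γ-unsaturated lactone F4 with H-1 already correct. Mild base (Et3N or DBU, CH2Cl2, rt) should then move the C2=C3 bond into conjugation with the lactone, erasing the C4 centre and coming back to the route at 33.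

Further compounds
F1 | step 17 | bridged hydroxy lactone (29 with free C10 hydroxyl; bridgeheads left open) | CC(C)(C)[Si](C)(C)O[C@@H]1C[C@@]2(CO[Si](C)(C)C(C)(C)C)C3(C(=O)OC)C=CC4(C(=O)O3)c3occc3C(=O)C[C@@](C)([C@@H]1C)[C@@]24O
F2 | step 17 | C10 carbinol dienoate (30 without the TES group) | CC(C)(C)[Si](C)(C)O[C@@H]1C[C@@]3(CO[Si](C)(C)C(C)(C)C)C(C(=O)OC)=CC=C2c4occc4C(=O)C[C@@](C)([C@@H]1C)[C@]23O
F3 | step 15 | furan-2-boronate (22 with a pinacolboryl group on furan C2) | CC(C)(C)[Si](C)(C)O[C@@H]1C=C(CO[Si](C)(C)C(C)(C)C)C(=O)[C@@](C)(CC(=O)c2ccoc2B2OC(C)(C)C(C)(C)O2)[C@@H]1C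
F4 | step 19 | β,γ-unsaturated lactone (C2=C3 alkene; H-1 cis to the C10 hydroxyl; C4 centre unassigned) | O[C@@H]1C[C@@]23COC(=O)C2C=C[C@H]2c4occc4C(=O)C[C@@](C)([C@@H]1C)[C@]23O
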